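(Readings and results are simulated with constants of no real substance; scatter was added.)

This closed, stirred, isothermal flask holds L and X: X adds to L to give the mono adduct D, and to D to give the bis adduct Z.

the same everywhere: L 0.50 M
- amber: X 0.70 equiv; run made earlier
- ochre: X 1.1 equiv; run made earlier
- flask: X 0.500 equiv; time 12 min

| run | time / min | D / % | Z / % | L / % |
|---|---|---|---|---|
| amber | 2.00 | 10 | 3 | 87 |
| amber | 4.00 | 19 | 1 | 84 |
| amber | 6.00 | 18 | 2 | 81 |
| amber | 8.00 | 23 | 1 | 78 |
| amber | 10.0 | 22 | 1 | 76 |
| amber | 12.0 | 25 | 0 | 77 |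
| amber | 15.0 | 26 | 3 | 74 |
| ochre | 2.00 | 18 | 1 | 83 |
| ochre | 4.00 | 24 | 1 | 75 |
| ochre | 6.00 | 27 | 2 | 68 |
| ochre | 8.00 | 28 | 1 | 68 |
| ochre | 10.0 | 29 | 1 | 66 |
| ochre | 12.0 | 30 | 1 | 62 |
| ochre | 15.0 | 31 | 4 | 64 |

(each reading ± 1.5 percentage points)

- the numbers in the tables scatter by 1.5 percentage points (one standard deviation)

1. equivalents of X to L, everything else as given, that leave most D at 12 min
2. the amount of D then, in percent of the L charged
3. the amount of D with the amounts as given

My bench rule treats X as the limiting reagent below one equivalent, one X per L, so 0.500 equiv of X should consume 0.500 equiv of L. The earlier runs test this with a ratio of L lost to X charged at 12.0 min: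

amber: 0.329

ochre: 0.345

mean: 0.337

The rule stops working here, since the mean stands far below 1. The capture fraction, L lost per equivalent of X charged, sets the L lost by 12.0 min against the X put in, so it belongs to that time, which is also the time asked. The ochre run reads L 83% at 2.00 min, 68% at 8.00 min and 64% at 15.0 min, a fall that slows without a clear stop. I take the slowing as X going elsewhere besides L.

For this flask I reckon:

L lost = 0.337 × 0.500 equiv = 16.9%

D = 16.9% − 1% of Z, as in the ochre run = 15.9%

The forecast gives more D than I do, 18%, and puts the best charge at 5 equiv with 62% of D, calling that “a long extrapolation, so the ranges are wide”.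

The flask gives 16.5% of D, and the best charge is 2.61 equiv, with 39.5% of D.

    Z ⇌ G (K = 5.80, k = 0.00230 s⁻¹)
    X ⇌ J (K = 5.30, k = 0.00472 s⁻¹)
    L + X → D + Q (k = 0.00448 M⁻¹ s⁻¹)
    X + D → Z + Q (k = 0.00387 M⁻¹ s⁻¹)

At the start, the forward step from X to J uses X at 2.1 times the rate of the path from L + X to D + Q. This flask keeps 82% of its L, a capture fraction of 0.360 against my 0.337. For the neighbour flask with 2.00 equiv of X, 0.337 foretells 67.4% of L lost, and that flask loses 55.7%, a capture fraction of 0.278.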